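**Retrosynthetic overview**
1. Ring A of the target (O1, C2 carbonyl, C3, C4, C5) has the carbon and oxygen pattern of a 3-acyltetronic acid. C4–Br maps onto the C4 enol, the acetoxy carbon C1' onto the carbonyl of a 3-butanoyl group, and the exocyclic C6HBr onto the CH2OH carbon of glyceric acid.
2. Late stage: C5=C6HBr comes from Br2/Et3N on the 5-methylene lactone, which comes from mesylate elimination of the C6 alcohol. C1'–OAc comes from oxazaborolidine-catalysed reduction of the C1' ketone, and C4–Br from C4–OH with a bromoiminium salt.
3. Key disconnection C3–C4: a base-induced Dieckmann closure of the 3-oxohexanoate ester of O-silylated methyl (R)-glycerate forms ring A, the only ring, in one operation.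
4. The β-keto ester comes from butanoyl Meldrum's acid by acylketene transfer onto the hydroxy ester, which is made from the commercial glycerate acetonide.

Key step: step 5

Assumption: C5 is drawn (R) throughout, as if the glycerate centre survived unchanged; any epimerisation there is harmless because C5 becomes sp2 in step 10 and both C5 epimers converge on 16.

**Step 1**
Reactants: 1 methyl (R)-2,2-dimethyl-1,3-dioxolane-4-carboxylate
Product: 2 methyl (R)-2,3-dihydroxypropanoate
Conditions: AcOH–H2O 4:1, rt → 40 °C; toluene azeotrope
Reagents that add atoms: none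
Why: Acid-catalysed acetal hydrolysis frees the 1,2-diol, while the methyl ester and the stereocentre, which takes no part, should stay untouched under these mild conditions.

**Step 2**
Reactants: 2 methyl (R)-2,3-dihydroxypropanoate
Product: 3 methyl (R)-3-(tert-butyldimethylsilyloxy)-2-hydroxypropanoate
Conditions: TBSCl (1.05 equiv), imidazole, CH2Cl2–DMF, 0 °C
Reagents that add atoms: tert-butyldimethylsilyl chloride, CC(C)(C)[Si](C)(C)Cl
Why: Sterically governed monosilylation, because the bulky silyl chloride reacts much faster at the primary hydroxyl than at the secondary one, which is flanked and deactivated by the ester.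

**Step 3**
Reactants: 4 Meldrum's acid (2,2-dimethyl-1,3-dioxane-4,6-dione); 5 butanoyl chloride
Product: 6 5-(1-hydroxybutylidene)-2,2-dimethyl-1,3-dioxane-4,6-dione
Conditions: pyridine (2 equiv), CH2Cl2, 0 °C → rt; dilute HCl wash
Reagents that add atoms: none
Why: C-acylation of the very acidic methylene of Meldrum's acid by an acid chloride under pyridine is the standard entry to enolised 5-acyl Meldrum's acids.

**Step 4**
Reactants: 3 methyl (R)-3-(tert-butyldimethylsilyloxy)-2-hydroxypropanoate; 6 5-(1-hydroxybutylidene)-2,2-dimethyl-1,3-dioxane-4,6-dione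
Product: 8 methyl (R)-3-(tert-butyldimethylsilyloxy)-2-(3-oxohexanoyloxy)propanoate, via butanoylketene 7 (not isolated)
Conditions: toluene, 110 °C
Reagents that add atoms: none
Why: Thermal retro-[4+2] fragmentation of 6 gives acylketene 7, which the secondary hydroxyl of 3 traps as the β-keto ester (acylketene transfer) under neutral conditions, so the stereocentre and the silyl ether are not disturbed.

**Step 5**
Reactants: 8 methyl (R)-3-(tert-butyldimethylsilyloxy)-2-(3-oxohexanoyloxy)propanoate
Product: 10 (R)-3-butanoyl-5-[(tert-butyldimethylsilyloxy)methyl]-4-hydroxyfuran-2(5H)-one, via potassium tetronate salt 9 (not isolated)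
Conditions: KOtBu (1.1 equiv), THF–t-BuOH, 0 °C → rt; then cold 0.5 M HCl, EtOAc
Reagents that add atoms: none
Why: KOtBu removes a proton from the methylene between the C2 ester carbonyl and the C1' ketone, the enolate carbon C3 adds to the methyl ester carbonyl (the future C4), methoxide leaves, and the trione formed loses its C3 proton to give the delocalised tetronate 9, a sink that pulls the preceding equilibria forward until acid work-up releases 10. The closest known reaction type is the Lacey–Dieckmann cyclisation of β-ketoacyl esters of α-hydroxy esters to 3-acyltetronic acids, which is established for 5-(oxymethyl) members made from protected glycerates. Ring A closes through bond C3–C4 in the 5-exo-trig mode, enolexo when the nucleophile is written as the C1' enolate. No stereocentre is created, and C5 is carried over from the glycerate, with any erosion there being of no consequence. The step needs enolisation at C3 rather than at the glycerate α-C–H, whose carbanion would expel silanolate or the acyloxy group; the gap of roughly ten pKa units together with about one equivalent of base secures this. The bulk of tert-butoxide also holds back cleavage of the β-ketoacyl ester.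

**Step 6**
Reactants: 10 (R)-3-butanoyl-5-[(tert-butyldimethylsilyloxy)methyl]-4-hydroxyfuran-2(5H)-one
Product: 11 (R)-4-bromo-3-butanoyl-5-[(tert-butyldimethylsilyloxy)methyl]furan-2(5H)-one
Conditions: (COBr)2 (1.2 equiv), DMF (1.3 equiv), CH2Cl2, 0 °C; then 10, 2,6-di-tert-butyl-4-methylpyridine, 0 °C → rt; rapid non-aqueous filtration, used at once
Reagents that add atoms: oxalyl bromide, O=C(Br)C(=O)Br
Why: Vilsmeier-type deoxybromination of a vinylogous acid, in which the C4 enol oxygen attacks the bromoiminium salt and bromide displaces DMF at C4 by addition–elimination, as known for tetronic acids and for cyclic 2-acyl-1,3-diones (which take the halogen at the ring carbon), while the hindered pyridine binds HBr so that the silyl ether should survive.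

**Step 7**
Reactants: 11 (R)-4-bromo-3-butanoyl-5-[(tert-butyldimethylsilyloxy)methyl]furan-2(5H)-one
Product: 12 (R)-4-bromo-5-[(tert-butyldimethylsilyloxy)methyl]-3-[(R)-1-hydroxybutyl]furan-2(5H)-one
Conditions: (S)-2-methyl-CBS-oxazaborolidine (20 mol %), catecholborane (1.5 equiv), toluene, −78 °C; then MeOH, pH 7 buffer
Reagents that add atoms: none
Why: Corey–Bakshi–Shibata reduction, in which the ketone binds the catalyst boron with the fully substituted alkenyl carbon C3 of ring A as the large group and n-propyl as the small one, so hydride should reach the Si face of C1' and set (R) (same sense as acetophenone to (R)-1-phenylethanol with the (S)-catalyst); reducing directly after step 6 also removes the second activating group from C4–Br before any amine base is used.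

**Step 8**
Reactants: 12 (R)-4-bromo-5-[(tert-butyldimethylsilyloxy)methyl]-3-[(R)-1-hydroxybutyl]furan-2(5H)-one
Product: 13 (R)-1-{(R)-4-bromo-5-[(tert-butyldimethylsilyloxy)methyl]-2-oxo-2,5-dihydrofuran-3-yl}butyl acetate
Conditions: Ac2O, pyridine, CH2Cl2, 0 °C → rt
Reagents that add atoms: acetic anhydride, CC(=O)OC(C)=O
Why: Ordinary O-acetylation leaves the C1'–O bond intact and so retains configuration, and pyridine alone, without a stronger nucleophilic catalyst, is chosen to spare the C4–Br bond.

**Step 9**
Reactants: 13 (R)-1-{(R)-4-bromo-5-[(tert-butyldimethylsilyloxy)methyl]-2-oxo-2,5-dihydrofuran-3-yl}butyl acetate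
Product: 14 (R)-1-[(R)-4-bromo-5-(hydroxymethyl)-2-oxo-2,5-dihydrofuran-3-yl]butyl acetate
Conditions: HF·pyridine, THF, 0 °C → rt (plastic vessel)
Reagents that add atoms: none
Why: Fluoride-driven Si–O cleavage in an acidic medium leaves acetate, lactone and vinyl bromide alone, whereas basic fluoride would risk deprotonation at C5.

**Step 10**
Reactants: 14 (R)-1-[(R)-4-bromo-5-(hydroxymethyl)-2-oxo-2,5-dihydrofuran-3-yl]butyl acetate
Product: 16 (R)-1-(4-bromo-5-methylene-2-oxo-2,5-dihydrofuran-3-yl)butyl acetate, via primary mesylate 15 (not isolated)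
Conditions: MsCl (1.2 equiv), Et3N (3 equiv), CH2Cl2, 0 °C → rt
Reagents that add atoms: none
Why: Mesylation followed by E1cB elimination, in which Et3N removes the vinylogously acidic C5–H of 15 and the 2-oxidofuran expels mesylate from C6 (a far better leaving group than the C1' acetate), a known way to 5-methylene butenolides that parallels the acylation–elimination of natural tetronates and erases the C5 stereocentre.

**Step 11**
Reactants: 16 (R)-1-(4-bromo-5-methylene-2-oxo-2,5-dihydrofuran-3-yl)butyl acetate
Product: 18 (R)-1-[(Z)-4-bromo-5-(bromomethylene)-2-oxo-2,5-dihydrofuran-3-yl]butyl acetate (target), via 5-bromo-5-(bromomethyl) lactone 17 (not isolated)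
Conditions: Br2 (1.0 equiv), CH2Cl2, 0 °C, dark; then Et3N (1.2 equiv), 0 °C
Reagents that add atoms: bromine, BrBr
Why: Bromination–dehydrobromination of a 5-methylene furanone, in which Br2 adds only to the enol-ether-like C5=C6 bond and Et3N removes C6–H with the labile, O1-stabilised tertiary C5–Br, the (Z) geometry being favoured because the C6 bromine turns away from the C4 bromine towards O1.

**Compound list**
1 | methyl (R)-2,2-dimethyl-1,3-dioxolane-4-carboxylate | COC(=O)[C@H]1COC(C)(C)O1 | starting material
2 | methyl (R)-2,3-dihydroxypropanoate | COC(=O)[C@H](O)CO | intermediate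
3 | methyl (R)-3-(tert-butyldimethylsilyloxy)-2-hydroxypropanoate | COC(=O)[C@H](O)CO[Si](C)(C)C(C)(C)C | intermediate
4 | Meldrum's acid | CC1(C)OC(=O)CC(=O)O1 | starting material
5 | butanoyl chloride | CCCC(Cl)=O | starting material
6 | 5-(1-hydroxybutylidene)-2,2-dimethyl-1,3-dioxane-4,6-dione | CCCC(O)=C1C(=O)OC(C)(C)OC1=O | intermediate
7 | butanoylketene (not isolated) | CCCC(=O)C=C=O | intermediate
8 | methyl (R)-3-(tert-butyldimethylsilyloxy)-2-(3-oxohexanoyloxy)propanoate | CCCC(=O)CC(=O)O[C@H](CO[Si](C)(C)C(C)(C)C)C(=O)OC | intermediate
9 | potassium salt of 10 (not isolated) | CCCC(=O)C1=C([O-])[C@@H](CO[Si](C)(C)C(C)(C)C)OC1=O.[K+] | intermediate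
10 | (R)-3-butanoyl-5-[(tert-butyldimethylsilyloxy)methyl]-4-hydroxyfuran-2(5H)-one | CCCC(=O)C1=C(O)[C@@H](CO[Si](C)(C)C(C)(C)C)OC1=O | intermediate
11 | (R)-4-bromo-3-butanoyl-5-[(tert-butyldimethylsilyloxy)methyl]furan-2(5H)-one | CCCC(=O)C1=C(Br)[C@@H](CO[Si](C)(C)C(C)(C)C)OC1=O | intermediate
12 | (R)-4-bromo-5-[(tert-butyldimethylsilyloxy)methyl]-3-[(R)-1-hydroxybutyl]furan-2(5H)-one | CCC[C@@H](O)C1=C(Br)[C@@H](CO[Si](C)(C)C(C)(C)C)OC1=O | intermediate
13 | (R)-1-{(R)-4-bromo-5-[(tert-butyldimethylsilyloxy)methyl]-2-oxo-2,5-dihydrofuran-3-yl}butyl acetate | CCC[C@@H](OC(C)=O)C1=C(Br)[C@@H](CO[Si](C)(C)C(C)(C)C)OC1=O | intermediate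
14 | (R)-1-[(R)-4-bromo-5-(hydroxymethyl)-2-oxo-2,5-dihydrofuran-3-yl]butyl acetate | CCC[C@@H](OC(C)=O)C1=C(Br)[C@@H](CO)OC1=O | intermediate
15 | (R)-1-{(R)-4-bromo-5-[(methylsulfonyloxy)methyl]-2-oxo-2,5-dihydrofuran-3-yl}butyl acetate (not isolated) | CCC[C@@H](OC(C)=O)C1=C(Br)[C@@H](COS(C)(=O)=O)OC1=O | intermediate
16 | (R)-1-(4-bromo-5-methylene-2-oxo-2,5-dihydrofuran-3-yl)butyl acetate | CCC[C@@H](OC(C)=O)C1=C(Br)C(=C)OC1=O | intermediate
17 | (R)-1-[4,5-dibromo-5-(bromomethyl)-2-oxo-2,5-dihydrofuran-3-yl]butyl acetate, both C5 epimers (not isolated) | CCC[C@@H](OC(C)=O)C1=C(Br)C(Br)(CBr)OC1=O | intermediate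
18 | (R)-1-[(Z)-4-bromo-5-(bromomethylene)-2-oxo-2,5-dihydrofuran-3-yl]butyl acetate | CCC[C@@H](OC(C)=O)C1=C(Br)/C(=C/Br)OC1=O | target

**Total step count:** 11
**Longest linear sequence:** 10 steps (1 → 18 through steps 1, 2 and 4–11). Step 3 is a one-step side branch.

**Steps most likely to fail**

Step 6. Three things could go wrong. Activation could occur at the exocyclic C1' enol oxygen instead of the ring C4 oxygen, so that bromide enters at the wrong carbon. The silyl ether could be lost to traces of HBr. The doubly activated C4–Br bond could hydrolyse back during handling.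

The fallback separates activation from halide delivery and forms no protic acid. Starting from 10, Tf2O and 2,6-lutidine in CH2Cl2 at −78 °C should give the C4 enol triflate F1, whose site of sulfonylation can be checked before bromide is introduced. LiBr in THF at 0 °C then exchanges sulfonate for bromide by addition–elimination at C4, and the route is rejoined at 11.

Step 7. Facial discrimination could be poor if the two flanks of the ketone differ too little in effective size, or if the lactone carbonyl competes for the catalyst boron. Conjugate hydride delivery with loss of bromide is a second hazard.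

The fallback gives up catalyst control in favour of resolution and inversion. Starting from 11, Zn(BH4)2 in Et2O at −20 °C (no nucleophilic solvent) should give the C1'-epimeric alcohols F2. Burkholderia cepacia lipase with vinyl acetate in MTBE should then acetylate the (R)-carbinol preferentially, as the empirical size rule for lipases predicts when the larger group has the higher priority, and this delivers 13 directly. The unreacted (S)-alcohol F3 is separated and inverted by a Mitsunobu reaction (PPh3, DIAD, AcOH, THF, 0 °C), which also gives 13.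

Step 5. β-Elimination of silanolate or of the acyloxy group could follow stray deprotonation at the glycerate α-carbon. Alkoxide cleavage of the β-ketoacyl ester could also outrun ring closure.

The fallback makes the same C3–C4 bond intermolecularly and closes ring A afterwards by lactonisation (O1–C2).
- Starting from 1, KOH in MeOH gives potassium (R)-2,2-dimethyl-1,3-dioxolane-4-carboxylate F4.
- (COCl)2 in Et2O at 0 °C gives the acid chloride F5.
- Soft enolisation of purchased methyl 3-oxohexanoate with MgCl2 and pyridine in CH2Cl2, followed by C-acylation with F5, gives the tricarbonyl ester F6.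
- TFA–H2O removes the acetonide, and the liberated secondary hydroxyl lactonises onto the methyl ester to give (R)-3-butanoyl-4-hydroxy-5-(hydroxymethyl)furan-2(5H)-one F7.
- TBSCl and imidazole silylate the primary hydroxyl (any enol silyl ether falls off on work-up), and the route is rejoined at 10.

**Further compounds**
F1 | step 6 | (R)-3-butanoyl-5-[(tert-butyldimethylsilyloxy)methyl]-2-oxo-2,5-dihydrofuran-4-yl trifluoromethanesulfonate | CCCC(=O)C1=C(OS(=O)(=O)C(F)(F)F)[C@@H](CO[Si](C)(C)C(C)(C)C)OC1=O
F2 | step 7 | (R)-4-bromo-5-[(tert-butyldimethylsilyloxy)methyl]-3-(1-hydroxybutyl)furan-2(5H)-one, both C1' epimers | CCCC(O)C1=C(Br)[C@@H](CO[Si](C)(C)C(C)(C)C)OC1=O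
F3 | step 7 | (R)-4-bromo-5-[(tert-butyldimethylsilyloxy)methyl]-3-[(S)-1-hydroxybutyl]furan-2(5H)-one | CCC[C@H](O)C1=C(Br)[C@@H](CO[Si](C)(C)C(C)(C)C)OC1=O
F4 | step 5 | potassium (R)-2,2-dimethyl-1,3-dioxolane-4-carboxylate | [K+].[O-]C(=O)[C@H]1COC(C)(C)O1
F5 | step 5 | (R)-2,2-dimethyl-1,3-dioxolane-4-carbonyl chloride | ClC(=O)[C@H]1COC(C)(C)O1
F6 | step 5 | methyl 2-[(R)-2,2-dimethyl-1,3-dioxolane-4-carbonyl]-3-oxohexanoate (C2 labile, largely enolised) | CCCC(=O)C(C(=O)OC)C(=O)[C@H]1COC(C)(C)O1
F7 | step 5 | (R)-3-butanoyl-4-hydroxy-5-(hydroxymethyl)furan-2(5H)-one | CCCC(=O)C1=C(O)[C@@H](CO)OC1=O
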